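The closed vessel holds starting material and partner, and the second and third substrates compete for that partner.

in all of them: second substrate 180 mM

|  | starting material | partner | third substrate | remark | time |
|---|---|---|---|---|---|
| eta | 36 mM | 22 mM | 72 mM | run made earlier |  |
| epsilon | 36 mM | 32 mM | 72 mM | run made earlier |  |
| alpha | 18 mM | 43.2 mM | 72 mM | run made earlier |  |
| flask | 36 mM | 43.2 mM | 72.0 mM |  | 40 h |

| run | time / h | target / % | starting material / % |
|---|---|---|---|
| eta | 2.00 | 9 | 88 |
| eta | 4.00 | 15 | 82 |
| eta | 10.0 | 16 | 70 |
| eta | 20.0 | 15 | 68 |
| eta | 40.0 | 8 | 61 |
| epsilon | 2.00 | 16 | 79 |
| epsilon | 4.00 | 23 | 75 |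
| epsilon | 10.0 | 22 | 62 |
| epsilon | 20.0 | 22 | 52 |
| epsilon | 40.0 | 10 | 51 |
| alpha | 2.00 | 21 | 75 |
| alpha | 4.00 | 32 | 63 |
| alpha | 10.0 | 43 | 48 |
| alpha | 20.0 | 37 | 41 |
| alpha | 40.0 | 32 | 35 |

(standard deviation of a reading: 2 percentage points)

1. when, up to 40 h, the flask holds most target
2. the amount of target, in percent of the starting material charged, at that time

- a species is counted by the starting material in it: one side product counts as two
- what was read earlier has a scatter of 2 percentage points, one standard deviation
- reactions considered so far: starting material + partner -> target; partner + target -> over-reaction product; second substrate + partner -> second product; third substrate + partner -> third product; starting material + target -> side product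

- Fastest rung, the partner: in this reckoning from the runs, alpha's starting material drops by 0.288 log units over the first reading interval and by a smaller 0.174 over the next. That reads as a partner lifetime in alpha of 3.99 h and, from the same drops, a starting-material lifetime of 5.47 h at the charged partner. The extra starting material in the flask shortens the partner lifetime to 3.06 h.
- Middle rung, coupling: that starting-material lifetime is longer than the partner's lifetime in the flask, so in this reckoning coupling in the flask stalls with about 42.9 % of the starting material charged made into target.
- Slowest rung, side step: eta's late decline of target, a reading with wide scatter, gives target a lifetime of 20.5 h at 36 mM of starting material, longer than the coupling lifetime.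
- Rule: coupling and the side step both scale with c(starting material), which cancels. Setting over-reaction aside, target therefore rises until c(partner)/c(target) falls to 0.320, the crossing ratio, the side constant over the coupling constant. This is the inverse of the selectivity factor.
- Own reckoning for the flask: the partner, decaying from its charge, meets the crossing ratio against the target made after 6.64 h. Thinning that target over this time by the side-step lifetime leaves 31.0 %, and the same reckoning with the thinned target puts the peak at 7.63 h.
- Forecast: 31 % at 7.5 h, noting that “this loss grows with starting material concentration”.
- Flask: 31.7 % at 8.08 h.

    starting material + partner → target (k = 4.05 M⁻¹ h⁻¹)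
    partner + target → over-reaction product (k = 0.772 M⁻¹ h⁻¹)
    second substrate + partner → second product (k = 0.648 M⁻¹ h⁻¹)
    third substrate + partner → third product (k = 1.19 M⁻¹ h⁻¹)
    starting material + target → side product (k = 1.26 M⁻¹ h⁻¹)

- Up to 8.08 h, coupling ran in the flask while partner fell to 9.24 % of its charge, and over-reaction product reached 1.91 %, less than the 11.8 % of side product; c(partner)/c(target) then stood at 0.350, against the crossing ratio of 0.320. By 40.0 h the flask held 43.3 % of side product and 18.7 % of target. In the neighbour charged with 72 mM of second substrate, the ratio at 40.0 h is 0.00352, below the crossing ratio, and target stands at 26.0 % after a best of 36.9 %.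

The earlier runs and the new flask were generated by integration from invented constants; noise was put on by code.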